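**Plan**
- Retrosynthesis cuts, in order: the six O–benzyl bonds (last step), the Cα=Cβ bond of the acrylate on C4 (Horner–Wadsworth–Emmons), O1–C2 and C2–C3 of the dihydrofuran together ([4+1] annulation), and C3–C3a (aryllithium plus oxalate).
- Enabling feature: C2 is a benzylic carbon bonded only to O1, C3, ring B and H, so it can enter as the carbanionic carbon of a ring-B benzylsulfonium ylide; O1, C7a, C3a and the ester-bearing C3 of ring A form the four-atom o-quinone methide partner.
- Forward: ring A is taken from protocatechualdehyde to a silyl-masked mandelate mesylate, and ring B becomes the benzylsulfonium salt of a chiral sulfide. The dihydrofuran (the only ring made) closes in the annulation; the aldehyde is then unmasked, the danshensu phosphonoacetate is joined by olefination, and all benzyl groups are removed together.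
- Stereochemistry: C2 from the chiral sulfide (ylide face, then inversion on ring closure); C3 trans to C2 through the anti betaine and ester equilibration; the side-chain centre from (R)-danshensu; the E-alkene from the olefination.

Key step: step 10

Assumption: the benzylide of (1R,4R,5R)-isothiocineole is taken to react on the face that gives the R,R-epoxide series with aryl aldehydes, which here corresponds, after inversion, to 2S (aryl outranks C3 at C2, hence the other letter); if a pilot run showed the opposite sense, the antipodal sulfide from (S)-limonene would be used.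

**Route**

Step 1
Reactants: 1 3,4-dihydroxybenzaldehyde
Product: 2 4-(benzyloxy)-3-hydroxybenzaldehyde
Conditions: BnBr, NaHCO3, NaI (cat.), DMF, 40 °C
Reagents that add atoms: benzyl bromide, BrCc1ccccc1
Why: The 4-OH, para to the formyl group, is the more acidic phenol, so bicarbonate ionises it selectively and Williamson etherification gives the 4-benzyl ether.

Step 2
Reactants: 2 4-(benzyloxy)-3-hydroxybenzaldehyde
Product: 3 4-(benzyloxy)-2-bromo-3-hydroxybenzaldehyde
Conditions: Br2, NaOAc, Fe powder (cat.), AcOH, rt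
Reagents that add atoms: bromine, BrBr
Why: Electrophilic aromatic bromination goes ortho to the free phenol at C2, the position also taken in the bromination of isovanillin, while acetate buffers the HBr and protects the benzyl ether.

Step 3
Reactants: 3 4-(benzyloxy)-2-bromo-3-hydroxybenzaldehyde
Product: 4 4-(benzyloxy)-2-bromo-3-(triisopropylsilyloxy)benzaldehyde
Conditions: TIPSOTf, 2,6-lutidine, CH2Cl2, 0 °C
Reagents that add atoms: triisopropylsilyl trifluoromethanesulfonate, CC(C)[Si](OS(=O)(=O)C(F)(F)F)(C(C)C)C(C)C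
Why: O-Silylation of the hindered phenol with a silyl triflate; the bulky triisopropylsilyl group is chosen because it should not shift to the neighbouring carbanion or alkoxide in steps 5 and 6 and is still cleaved by fluoride in step 10.

Step 4
Reactants: 4 4-(benzyloxy)-2-bromo-3-(triisopropylsilyloxy)benzaldehyde
Product: 5 1-(benzyloxy)-3-bromo-4-(dimethoxymethyl)-2-(triisopropylsilyloxy)benzene
Conditions: HC(OMe)3, MeOH, PPTS (cat.), rt; Et3N quench
Reagents that add atoms: trimethyl orthoformate, COC(OC)OC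
Why: Acid-catalysed acetalisation with orthoformate as water scavenger masks the aldehyde against the organolithium, the hydride and the sulfur ylide used later.

Step 5
Reactants: 5 1-(benzyloxy)-3-bromo-4-(dimethoxymethyl)-2-(triisopropylsilyloxy)benzene, 6 dimethyl oxalate
Product: 8 methyl 2-[3-(benzyloxy)-6-(dimethoxymethyl)-2-(triisopropylsilyloxy)phenyl]-2-oxoacetate, via aryllithium 7 (not isolated)
Conditions: n-BuLi, THF, –78 °C, 10 min; cannulated into 6 (3 equiv), THF, –78 °C; aq. NH4Cl
Reagents that add atoms: none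
Why: Bromine–lithium exchange is fast at –78 °C, and the acetal-chelated aryllithium acylates excess dimethyl oxalate once under inverse addition to give the aryl glyoxylate (bond C3–C3a).

Step 6
Reactants: 8 methyl 2-[3-(benzyloxy)-6-(dimethoxymethyl)-2-(triisopropylsilyloxy)phenyl]-2-oxoacetate
Product: 9 methyl 2-[3-(benzyloxy)-6-(dimethoxymethyl)-2-(triisopropylsilyloxy)phenyl]-2-hydroxyacetate (racemic)
Conditions: NaBH4, CeCl3·7H2O, MeOH/THF, –40 °C; AcOH quench at –40 °C
Reagents that add atoms: none
Why: Chemoselective borohydride reduction of the activated α-keto group over the ester, kept cold and quenched with acid so that the alkoxide cannot take over the silyl group; the new centre is racemic and is erased in step 10.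

Step 7
Reactants: 9 methyl 2-[3-(benzyloxy)-6-(dimethoxymethyl)-2-(triisopropylsilyloxy)phenyl]-2-hydroxyacetate
Product: 10 methyl 2-[3-(benzyloxy)-6-(dimethoxymethyl)-2-(triisopropylsilyloxy)phenyl]-2-(methylsulfonyloxy)acetate (racemic)
Conditions: MsCl, Et3N, CH2Cl2, –20 °C; cold aqueous work-up, used at once
Reagents that add atoms: methanesulfonyl chloride, CS(=O)(=O)Cl
Why: Mesylation of the secondary alcohol through sulfene; the adjacent ester retards ionisation so the mesylate can be handled, and unlike an α-sulfonyl ester it has no carbon acid that would be deprotonated in preference to phenoxide-driven loss of the leaving group in step 10.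

Step 8
Reactants: 11 [3,4-bis(benzyloxy)phenyl]methanol
Product: 12 1,2-bis(benzyloxy)-4-(bromomethyl)benzene
Conditions: PBr3, CH2Cl2, 0 °C
Reagents that add atoms: phosphorus tribromide, BrP(Br)Br
Why: Conversion of a primary benzylic alcohol into the bromide by SN2 displacement on its phosphite ester.

Step 9
Reactants: 12 1,2-bis(benzyloxy)-4-(bromomethyl)benzene, 13 (1R,4R,5R)-isothiocineole
Product: 14 (1R,4R,5R,6R)-6-[3,4-bis(benzyloxy)benzyl]-4,7,7-trimethyl-6-thiabicyclo[3.2.1]octan-6-ium trifluoromethanesulfonate (benzyl on the exo face of sulfur)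
Conditions: LiOTf, CH2Cl2/H2O, rt; crystallisation
Reagents that add atoms: lithium trifluoromethanesulfonate, [Li+].[O-]S(=O)(=O)C(F)(F)F
Why: S-Alkylation of the sulfide by the reactive benzylic bromide on its less hindered exo lone pair, with anion metathesis to the non-nucleophilic triflate so that a single sulfur epimer can be crystallised.

Step 10
Reactants: 10 methyl 2-[3-(benzyloxy)-6-(dimethoxymethyl)-2-(triisopropylsilyloxy)phenyl]-2-(methylsulfonyloxy)acetate, 14 (1R,4R,5R,6R)-6-[3,4-bis(benzyloxy)benzyl]-4,7,7-trimethyl-6-thiabicyclo[3.2.1]octan-6-ium trifluoromethanesulfonate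
Product: 18 methyl (2S,3S)-7-(benzyloxy)-2-[3,4-bis(benzyloxy)phenyl]-4-(dimethoxymethyl)-2,3-dihydrobenzofuran-3-carboxylate, via sulfonium benzylide 15 (not isolated), via o-quinone methide 16 (not isolated), via betaine 17 (not isolated)
Conditions: CsF, 18-crown-6, Cs2CO3, MeCN/CH2Cl2, –30 → 0 °C, 10 added slowly to 14 (1.3 equiv); pH 7 buffer quench
Reagents that add atoms: none
Why: Proposed new method: fluoride removes the silyl group of 10 and the phenoxide expels mesylate to give o-quinone methide 16, whose exocyclic carbon (the future C3) is activated by both the ring carbonyl and the ester; benzylide 15, formed reversibly from 14 and carbonate, adds there (bond C2–C3) to give betaine 17, whose phenoxide then displaces the sulfide from the benzylic carbon (bond O1–C2). The closest known reactions are the formal [4+1] annulation of fluoride- or base-generated o-quinone methides with sulfonium ylides to trans-2,3-dihydrobenzofurans and the asymmetric benzylidene transfer from isothiocineole-derived sulfonium salts to aldehydes and imines; untested are the ester on the methide carbon and a chiral semi-stabilised ylide in this annulation. The dihydrofuran, the only ring formed, closes by 5-exo-tet SN2 with inversion at C2. C2 is set by the sulfide, which fixes the conformation and the open face of the ylide; addition to the strongly electrophilic methide should be irreversible, so this face becomes R at the sulfonium-bearing carbon of 17 and, after inversion, 2S. C3 is set relative to C2: the trans ester arises from the anti betaine and is also the thermodynamic epimer, reachable under the carbonate through the ester enolate. The step needs C-attack of the ylide on the methide ahead of benzyl transfer from 14 to the phenoxide, epoxidation of an aldehyde, or methide dimerisation; this is secured by the acetal mask, by a leaving group that departs from the phenoxide faster than any bimolecular alkylation, and by slow release of 16 into excess 14 at low temperature.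

Step 11
Reactants: 18 methyl (2S,3S)-7-(benzyloxy)-2-[3,4-bis(benzyloxy)phenyl]-4-(dimethoxymethyl)-2,3-dihydrobenzofuran-3-carboxylate
Product: 19 methyl (2S,3S)-7-(benzyloxy)-2-[3,4-bis(benzyloxy)phenyl]-4-formyl-2,3-dihydrobenzofuran-3-carboxylate
Conditions: TsOH·H2O (cat.), acetone/H2O, rt
Reagents that add atoms: water, O
Why: Acid-catalysed hydrolysis of an electron-rich aryl dimethyl acetal, mild enough to leave the esters, the benzyl ethers and the trans ring untouched.

Step 12
Reactants: 20 (R)-3-(3,4-dihydroxyphenyl)-2-hydroxypropanoic acid (danshensu; the sodium salt serves equally)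
Product: 21 benzyl (R)-3-[3,4-bis(benzyloxy)phenyl]-2-hydroxypropanoate
Conditions: BnBr (3.3 equiv), K2CO3, DMF, rt, under argon
Reagents that add atoms: benzyl bromide, BrCc1ccccc1
Why: Williamson and carboxylate alkylation: carbonate ionises the two phenols and the acid but not the secondary alcohol, so the 2-OH stays free and the stereocentre is untouched.

Step 13
Reactants: 21 benzyl (R)-3-[3,4-bis(benzyloxy)phenyl]-2-hydroxypropanoate, 22 2-(diethoxyphosphoryl)acetic acid
Product: 23 benzyl (R)-3-[3,4-bis(benzyloxy)phenyl]-2-{[2-(diethoxyphosphoryl)acetyl]oxy}propanoate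
Conditions: EDC·HCl, DMAP (cat.), CH2Cl2, 0 °C → rt
Reagents that add atoms: none
Why: Carbodiimide (Steglich) esterification of the secondary alcohol with the phosphonoacetic acid, which does not touch the C–O stereocentre.

Step 14
Reactants: 19 methyl (2S,3S)-7-(benzyloxy)-2-[3,4-bis(benzyloxy)phenyl]-4-formyl-2,3-dihydrobenzofuran-3-carboxylate, 23 benzyl (R)-3-[3,4-bis(benzyloxy)phenyl]-2-{[2-(diethoxyphosphoryl)acetyl]oxy}propanoate
Product: 24 methyl (2S,3S)-7-(benzyloxy)-4-[(E)-3-{[(R)-1-(benzyloxy)-3-[3,4-bis(benzyloxy)phenyl]-1-oxopropan-2-yl]oxy}-3-oxoprop-1-en-1-yl]-2-[3,4-bis(benzyloxy)phenyl]-2,3-dihydrobenzofuran-3-carboxylate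
Conditions: LiCl, i-Pr2NEt, MeCN, rt
Reagents that add atoms: none
Why: Horner–Wadsworth–Emmons olefination under Masamune–Roush conditions gives the E-acrylate, and the weak amine base spares the acidic C3–H and the α-acyloxy ester centre.

Step 15
Reactants: 24 methyl (2S,3S)-7-(benzyloxy)-4-[(E)-3-{[(R)-1-(benzyloxy)-3-[3,4-bis(benzyloxy)phenyl]-1-oxopropan-2-yl]oxy}-3-oxoprop-1-en-1-yl]-2-[3,4-bis(benzyloxy)phenyl]-2,3-dihydrobenzofuran-3-carboxylate
Product: 25 monomethyl lithospermate
Conditions: BCl3, C6HMe5, CH2Cl2, –78 → 0 °C; MeOH quench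
Reagents that add atoms: none
Why: Lewis-acid debenzylation: BCl3 cleaves the five aryl benzyl ethers and the benzyl ester while pentamethylbenzene traps the benzyl cations by Friedel–Crafts alkylation, leaving the methyl ester, the acrylate and the three stereocentres in place.

**Compound list**
1 | 3,4-dihydroxybenzaldehyde (protocatechualdehyde) | O=Cc1ccc(O)c(O)c1 | starting material
2 | 4-(benzyloxy)-3-hydroxybenzaldehyde | O=Cc1ccc(OCc2ccccc2)c(O)c1 | intermediate
3 | 4-(benzyloxy)-2-bromo-3-hydroxybenzaldehyde | O=Cc1ccc(OCc2ccccc2)c(O)c1Br | intermediate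
4 | 4-(benzyloxy)-2-bromo-3-(triisopropylsilyloxy)benzaldehyde | O=Cc1ccc(OCc2ccccc2)c(O[Si](C(C)C)(C(C)C)C(C)C)c1Br | intermediate
5 | 1-(benzyloxy)-3-bromo-4-(dimethoxymethyl)-2-(triisopropylsilyloxy)benzene | COC(OC)c1ccc(OCc2ccccc2)c(O[Si](C(C)C)(C(C)C)C(C)C)c1Br | intermediate
6 | dimethyl oxalate | COC(=O)C(=O)OC | starting material
7 | [3-(benzyloxy)-6-(dimethoxymethyl)-2-(triisopropylsilyloxy)phenyl]lithium | [Li]c1c(C(OC)OC)ccc(OCc2ccccc2)c1O[Si](C(C)C)(C(C)C)C(C)C | intermediate
8 | methyl 2-[3-(benzyloxy)-6-(dimethoxymethyl)-2-(triisopropylsilyloxy)phenyl]-2-oxoacetate | COC(=O)C(=O)c1c(C(OC)OC)ccc(OCc2ccccc2)c1O[Si](C(C)C)(C(C)C)C(C)C | intermediate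
9 | methyl 2-[3-(benzyloxy)-6-(dimethoxymethyl)-2-(triisopropylsilyloxy)phenyl]-2-hydroxyacetate (racemic) | COC(=O)C(O)c1c(C(OC)OC)ccc(OCc2ccccc2)c1O[Si](C(C)C)(C(C)C)C(C)C | intermediate
10 | methyl 2-[3-(benzyloxy)-6-(dimethoxymethyl)-2-(triisopropylsilyloxy)phenyl]-2-(methylsulfonyloxy)acetate (racemic) | COC(=O)C(OS(C)(=O)=O)c1c(C(OC)OC)ccc(OCc2ccccc2)c1O[Si](C(C)C)(C(C)C)C(C)C | intermediate
11 | [3,4-bis(benzyloxy)phenyl]methanol | OCc1ccc(OCc2ccccc2)c(OCc2ccccc2)c1 | starting material
12 | 1,2-bis(benzyloxy)-4-(bromomethyl)benzene | BrCc1ccc(OCc2ccccc2)c(OCc2ccccc2)c1 | intermediate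
13 | (1R,4R,5R)-4,7,7-trimethyl-6-thiabicyclo[3.2.1]octane ((+)-isothiocineole) | C[C@@H]1CC[C@@H]2C[C@H]1SC2(C)C | starting material
14 | (1R,4R,5R,6R)-6-[3,4-bis(benzyloxy)benzyl]-4,7,7-trimethyl-6-thiabicyclo[3.2.1]octan-6-ium trifluoromethanesulfonate | C[C@@H]1CC[C@@H]2C[C@H]1[S@@+](Cc1ccc(OCc3ccccc3)c(OCc3ccccc3)c1)C2(C)C.[O-]S(=O)(=O)C(F)(F)F | intermediate
15 | sulfonium benzylide of 14 (ylide carbon bearing ring B, exo on sulfur) | C[C@@H]1CC[C@@H]2C[C@H]1[S@@+]([CH-]c1ccc(OCc3ccccc3)c(OCc3ccccc3)c1)C2(C)C | intermediate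
16 | methyl 2-[3-(benzyloxy)-6-(dimethoxymethyl)-2-oxocyclohexa-3,5-dien-1-ylidene]acetate (o-quinone methide, either alkene geometry) | COC(=O)C=C1C(=O)C(OCc2ccccc2)=CC=C1C(OC)OC | intermediate
17 | betaine: methyl 2-[3-(benzyloxy)-6-(dimethoxymethyl)-2-oxidophenyl]-3-[3,4-bis(benzyloxy)phenyl]-3-(isothiocineol-6-ium-6-yl)propanoate, R at the sulfonium-bearing carbon, ester-bearing carbon as formed | C[C@@H]1CC[C@@H]2C[C@H]1[S@@+]([C@@H](c1ccc(OCc3ccccc3)c(OCc3ccccc3)c1)C(C(=O)OC)c1c(C(OC)OC)ccc(OCc3ccccc3)c1[O-])C2(C)C | intermediate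
18 | methyl (2S,3S)-7-(benzyloxy)-2-[3,4-bis(benzyloxy)phenyl]-4-(dimethoxymethyl)-2,3-dihydrobenzofuran-3-carboxylate | COC(=O)[C@H]1c2c(C(OC)OC)ccc(OCc3ccccc3)c2O[C@@H]1c1ccc(OCc3ccccc3)c(OCc3ccccc3)c1 | intermediate
19 | methyl (2S,3S)-7-(benzyloxy)-2-[3,4-bis(benzyloxy)phenyl]-4-formyl-2,3-dihydrobenzofuran-3-carboxylate | COC(=O)[C@H]1c2c(C=O)ccc(OCc3ccccc3)c2O[C@@H]1c1ccc(OCc3ccccc3)c(OCc3ccccc3)c1 | intermediate
20 | (R)-3-(3,4-dihydroxyphenyl)-2-hydroxypropanoic acid (danshensu) | O[C@H](Cc1ccc(O)c(O)c1)C(=O)O | starting material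
21 | benzyl (R)-3-[3,4-bis(benzyloxy)phenyl]-2-hydroxypropanoate | O[C@H](Cc1ccc(OCc2ccccc2)c(OCc2ccccc2)c1)C(=O)OCc1ccccc1 | intermediate
22 | 2-(diethoxyphosphoryl)acetic acid | CCOP(=O)(CC(=O)O)OCC | starting material
23 | benzyl (R)-3-[3,4-bis(benzyloxy)phenyl]-2-{[2-(diethoxyphosphoryl)acetyl]oxy}propanoate | CCOP(=O)(OCC)CC(=O)O[C@H](Cc1ccc(OCc2ccccc2)c(OCc2ccccc2)c1)C(=O)OCc1ccccc1 | intermediate
24 | methyl (2S,3S)-7-(benzyloxy)-4-[(E)-3-{[(R)-1-(benzyloxy)-3-[3,4-bis(benzyloxy)phenyl]-1-oxopropan-2-yl]oxy}-3-oxoprop-1-en-1-yl]-2-[3,4-bis(benzyloxy)phenyl]-2,3-dihydrobenzofuran-3-carboxylate | COC(=O)[C@H]1c2c(/C=C/C(=O)O[C@H](Cc3ccc(OCc4ccccc4)c(OCc4ccccc4)c3)C(=O)OCc3ccccc3)ccc(OCc3ccccc3)c2O[C@@H]1c1ccc(OCc3ccccc3)c(OCc3ccccc3)c1 | intermediate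
25 | monomethyl lithospermate | COC(=O)[C@H]1c2c(/C=C/C(=O)O[C@H](Cc3ccc(O)c(O)c3)C(=O)O)ccc(O)c2O[C@@H]1c1ccc(O)c(O)c1 | target

**Step count**
Total: 15 steps. Longest linear sequence: 11 steps (steps 1–7, 10, 11, 14, 15).

**Steps most likely to fail**

Step 10 (Proposed new method). The quinone methide may be consumed by dimerisation or by fluoride and carbonate before the ylide reaches it. The sulfonium salt may transfer its benzyl group to the phenoxide. Facial control by the sulfide may be incomplete or of the opposite sense. Prolonged base may open the product by β-elimination across C3–C2. A cis ester, if it persists, would be equilibrated with a little DBU.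

Step 15. Cleavage of the benzyl ester may lag behind that of the aryl ethers, and warming in the presence of BCl3 may ionise the C2–O1 bond or alkylate the freed catechols.

The fallback separates release of the carboxyl group from the Lewis-acid step. It sets out from 20 and 19 and returns at 25. Alkylation of 20 with 4-methoxybenzyl chloride and K2CO3 in DMF should give 4-methoxybenzyl (R)-3-{3,4-bis[(4-methoxybenzyl)oxy]phenyl}-2-hydroxypropanoate F1. Esterification with 22 (EDC·HCl, DMAP) should give its 2-(diethoxyphosphoryl)acetate F2. Olefination of 19 with F2 (LiCl, i-Pr2NEt) should give the analogue of 24 that carries 4-methoxybenzyl groups on the danshensu part, F3. Trifluoroacetic acid with anisole at 0 °C should remove the 4-methoxybenzyl ester and ethers by acidolysis to give (R)-2-{[(E)-3-{(2S,3S)-7-(benzyloxy)-2-[3,4-bis(benzyloxy)phenyl]-3-(methoxycarbonyl)-2,3-dihydrobenzofuran-4-yl}acryloyl]oxy}-3-(3,4-dihydroxyphenyl)propanoic acid F4. BCl3 with pentamethylbenzene at –78 °C then only has to cleave three aryl benzyl ethers to reach 25.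

Step 14. Olefination at the hindered C4 aldehyde, flanked by the C3 ester, may be slow, and long exposure to base could open the ring by elimination or erode the side-chain centre.

The fallback forms the alkene first and the ester bond second. It sets out from 19 and returns at 24. Knoevenagel–Doebner condensation of 19 with malonic acid (pyridine, piperidine cat., 80 °C) should give (E)-3-{(2S,3S)-7-(benzyloxy)-2-[3,4-bis(benzyloxy)phenyl]-3-(methoxycarbonyl)-2,3-dihydrobenzofuran-4-yl}acrylic acid F5. Steglich esterification of F5 with alcohol 21 (EDC·HCl, DMAP, CH2Cl2) should give 24.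

**Further compounds**
F1 | step 15 | 4-methoxybenzyl (R)-3-{3,4-bis[(4-methoxybenzyl)oxy]phenyl}-2-hydroxypropanoate | O[C@H](Cc1ccc(OCc2ccc(OC)cc2)c(OCc2ccc(OC)cc2)c1)C(=O)OCc1ccc(OC)cc1
F2 | step 15 | 4-methoxybenzyl (R)-3-{3,4-bis[(4-methoxybenzyl)oxy]phenyl}-2-{[2-(diethoxyphosphoryl)acetyl]oxy}propanoate | CCOP(=O)(OCC)CC(=O)O[C@H](Cc1ccc(OCc2ccc(OC)cc2)c(OCc2ccc(OC)cc2)c1)C(=O)OCc1ccc(OC)cc1
F3 | step 15 | methyl (2S,3S)-7-(benzyloxy)-2-[3,4-bis(benzyloxy)phenyl]-4-[(E)-3-{[(R)-3-{3,4-bis[(4-methoxybenzyl)oxy]phenyl}-1-[(4-methoxybenzyl)oxy]-1-oxopropan-2-yl]oxy}-3-oxoprop-1-en-1-yl]-2,3-dihydrobenzofuran-3-carboxylate | COC(=O)[C@H]1c2c(/C=C/C(=O)O[C@H](Cc3ccc(OCc4ccc(OC)cc4)c(OCc4ccc(OC)cc4)c3)C(=O)OCc3ccc(OC)cc3)ccc(OCc3ccccc3)c2O[C@@H]1c1ccc(OCc3ccccc3)c(OCc3ccccc3)c1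
F4 | step 15 | (R)-2-{[(E)-3-{(2S,3S)-7-(benzyloxy)-2-[3,4-bis(benzyloxy)phenyl]-3-(methoxycarbonyl)-2,3-dihydrobenzofuran-4-yl}acryloyl]oxy}-3-(3,4-dihydroxyphenyl)propanoic acid | COC(=O)[C@H]1c2c(/C=C/C(=O)O[C@H](Cc3ccc(O)c(O)c3)C(=O)O)ccc(OCc3ccccc3)c2O[C@@H]1c1ccc(OCc3ccccc3)c(OCc3ccccc3)c1
F5 | step 14 | (E)-3-{(2S,3S)-7-(benzyloxy)-2-[3,4-bis(benzyloxy)phenyl]-3-(methoxycarbonyl)-2,3-dihydrobenzofuran-4-yl}acrylic acid | COC(=O)[C@H]1c2c(/C=C/C(=O)O)ccc(OCc3ccccc3)c2O[C@@H]1c1ccc(OCc3ccccc3)c(OCc3ccccc3)c1
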